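**Retrosynthetic overview**
- The target is released at the end by hydrogenolysis of a pentadecabenzyl ether. The sixteenth hydroxyl comes from a last formyl-to-phenol oxidation.
- Rings C, D, E and F are attached one after another to an A–B dimer phenol. Each cycle is a copper-catalysed etherification of a hindered phenol with a bromo-benzaldehyde, followed by Baeyer–Villiger conversion of the formyl group into the next phenol.
- Ring A is not coupled but built on the ring B oxygen. The key C–C bond is an intermolecular Claisen-type acylation of the bis-silyl dienolate of methyl acetoacetate by an aryloxymalonyl chloride; a magnesium-mediated Dieckmann closure then aromatises to the phloroglucinol ring.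
- Ring order: B is brought in from 4-bromo-2,6-difluorobenzaldehyde, A is formed de novo, then C, D, E and F are attached in that order.

**Assumption:** the target has no stereocentre and is achiral, so there is no enantiomer to select. Intermediates 11 and 15–17 carry one labile stereocentre and are used as racemates; 13, 14 and 16 are used as E/Z mixtures.

**Route**

Step 1
Reactants: 1 4-bromo-2,6-difluorobenzaldehyde
Product: 2 2,6-bis(benzyloxy)-4-bromobenzaldehyde
Conditions: BnOH (2.4 equiv), Cs2CO3, DMF, 70 °C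
Reagents that add atoms: benzyl alcohol OCc1ccccc1
Why: Twofold SNAr, because both fluorines are ortho to the formyl group and are far better leaving groups than the para bromide.

Step 2
Reactants: 2 2,6-bis(benzyloxy)-4-bromobenzaldehyde
Product: 4 2,6-bis(benzyloxy)-4-bromophenol, via aryl formate 3 (not isolated)
Conditions: mCPBA, CH2Cl2, 0 °C to rt; then K2CO3 (cat.), MeOH, rt
Reagents that add atoms: 3-chloroperoxybenzoic acid OOC(=O)c1cccc(Cl)c1
Why: Baeyer–Villiger oxidation in which the electron-rich 2,6-dialkoxyaryl group migrates, followed by methanolysis of the formate.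

Step 3
Reactants: 4 2,6-bis(benzyloxy)-4-bromophenol
Product: 5 2-(allyloxy)-1,3-bis(benzyloxy)-5-bromobenzene
Conditions: allyl bromide, K2CO3, DMF, 40 °C
Reagents that add atoms: allyl bromide C=CCBr
Why: Williamson etherification installs a temporary group that is orthogonal to benzyl and stable to all later acidic and basic steps.

Step 4
Reactants: 5 2-(allyloxy)-1,3-bis(benzyloxy)-5-bromobenzene
Product: 8 4-(allyloxy)-3,5-bis(benzyloxy)phenol, via aryllithium 6 (not isolated), via dimethyl arylboronate 7 (not isolated)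
Conditions: n-BuLi, THF, −78 °C; B(OMe)3, −78 °C to 0 °C; then 30% H2O2, 0 °C to rt
Reagents that add atoms: hydrogen peroxide OO
Why: Bromine–lithium exchange, borylation and oxidative C–B to C–O migration convert the aryl bromide cleanly into the phenol.

Step 5
Reactants: 8 4-(allyloxy)-3,5-bis(benzyloxy)phenol; 9 dimethyl 2-chloromalonate
Product: 10 dimethyl 2-[4-(allyloxy)-3,5-bis(benzyloxy)phenoxy]malonate
Conditions: K2CO3, acetone, reflux
Reagents that add atoms: none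
Why: SN2 O-alkylation of the phenoxide by the chloromalonate (Williamson type) places the future ring A carbon on the ring B oxygen.

Step 6
Reactants: 10 dimethyl 2-[4-(allyloxy)-3,5-bis(benzyloxy)phenoxy]malonate
Product: 11 2-[4-(allyloxy)-3,5-bis(benzyloxy)phenoxy]-3-methoxy-3-oxopropanoic acid (racemic)
Conditions: KOH (1.0 equiv), THF–MeOH–H2O, 0 °C; then 1 M HCl, 0 °C
Reagents that add atoms: potassium hydroxide [K+].[OH-]
Why: Selective monosaponification of a symmetric malonate, since the carboxylate formed shields the second ester.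

Step 7
Reactants: 12 methyl acetoacetate
Product: 13 methyl 3-(trimethylsilyloxy)but-2-enoate (E/Z mixture)
Conditions: Me3SiCl, Et3N, hexane, rt
Reagents that add atoms: chlorotrimethylsilane C[Si](C)(C)Cl
Why: O-silylation of the enolised beta-keto ester gives the silyl enol ether.

Step 8
Reactants: 13 methyl 3-(trimethylsilyloxy)but-2-enoate
Product: 14 1-methoxy-1,3-bis(trimethylsilyloxy)buta-1,3-diene
Conditions: LDA, THF, −78 °C; then Me3SiCl, −78 °C to rt
Reagents that add atoms: chlorotrimethylsilane C[Si](C)(C)Cl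
Why: Gamma-deprotonation and O-silylation give the bis-silyl dienolate, a neutral equivalent of the acetoacetate dianion.

Step 9
Reactants: 11 2-[4-(allyloxy)-3,5-bis(benzyloxy)phenoxy]-3-methoxy-3-oxopropanoic acid; 14 1-methoxy-1,3-bis(trimethylsilyloxy)buta-1,3-diene
Product: 17 dimethyl 2-[4-(allyloxy)-3,5-bis(benzyloxy)phenoxy]-3,5-dioxoheptanedioate (racemic; keto–enol mixture), via acid chloride 15 (not isolated), via silyl enol ether 16 (not isolated)
Conditions: (COCl)2, DMF (cat.), CH2Cl2, 0 °C to rt, evaporate; then 14, CH2Cl2, −78 °C to rt; aq. HCl work-up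
Reagents that add atoms: none
Why: Intermolecular Mukaiyama-type crossed Claisen condensation in which the terminal carbon of the dienolate is C-acylated by the acid chloride under base-free conditions, so the acidic malonyl C–H does no harm; no lasting stereocentre is created.

Step 10
Reactants: 17 dimethyl 2-[4-(allyloxy)-3,5-bis(benzyloxy)phenoxy]-3,5-dioxoheptanedioate
Product: 18 methyl 3-[4-(allyloxy)-3,5-bis(benzyloxy)phenoxy]-2,4,6-trihydroxybenzoate
Conditions: Mg(OMe)2 (3 equiv), MeOH, reflux; then 1 M HCl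
Reagents that add atoms: none
Why: Magnesium-templated Dieckmann (intramolecular Claisen) attack of the beta-keto ester carbon on the aryloxy-substituted ester, made irreversible by aromatisation to the phloroglucinol ring, while O-acylation products reopen under methoxide.

Step 11
Reactants: 18 methyl 3-[4-(allyloxy)-3,5-bis(benzyloxy)phenoxy]-2,4,6-trihydroxybenzoate
Product: 19 methyl 3-[4-(allyloxy)-3,5-bis(benzyloxy)phenoxy]-2,4,6-tris(benzyloxy)benzoate
Conditions: BnBr (4 equiv), K2CO3, DMF, 70 °C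
Reagents that add atoms: benzyl bromide BrCc1ccccc1
Why: Williamson O-benzylation, done while the ester still deactivates the ring so that C-benzylation of the phloroglucinol is suppressed.

Step 12
Reactants: 19 methyl 3-[4-(allyloxy)-3,5-bis(benzyloxy)phenoxy]-2,4,6-tris(benzyloxy)benzoate
Product: 20 3-[4-(allyloxy)-3,5-bis(benzyloxy)phenoxy]-2,4,6-tris(benzyloxy)benzoic acid
Conditions: KOH (excess), 1,4-dioxane–MeOH–H2O, reflux; then 1 M HCl, 0 °C
Reagents that add atoms: potassium hydroxide [K+].[OH-]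
Why: Forcing saponification of the doubly ortho-substituted ester; benzyl and allyl ethers are inert to aqueous hydroxide.

Step 13
Reactants: 20 3-[4-(allyloxy)-3,5-bis(benzyloxy)phenoxy]-2,4,6-tris(benzyloxy)benzoic acid
Product: 21 2-(allyloxy)-1,3-bis(benzyloxy)-5-[2,4,6-tris(benzyloxy)phenoxy]benzene
Conditions: Ag2CO3 (10 mol%), AcOH (5 mol%), DMSO, 120 °C
Reagents that add atoms: none
Why: Silver-catalysed protodecarboxylation, which is especially easy for benzoic acids with two ortho alkoxy groups.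

Step 14
Reactants: 21 2-(allyloxy)-1,3-bis(benzyloxy)-5-[2,4,6-tris(benzyloxy)phenoxy]benzene
Product: 22 2,6-bis(benzyloxy)-4-[2,4,6-tris(benzyloxy)phenoxy]phenol (A–B dimer phenol)
Conditions: Pd(PPh3)4 (5 mol%), morpholine, THF, rt
Reagents that add atoms: none
Why: Tsuji–Trost deallylation removes only the allyl ether and frees the hindered ring B phenol.

Step 15
Reactants: 23 5-bromo-1,2,3-trimethoxybenzene
Product: 24 6-bromo-2,3,4-trimethoxybenzaldehyde
Conditions: Cl2CHOMe, TiCl4, CH2Cl2, −10 °C to rt; ice-water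
Reagents that add atoms: dichloromethyl methyl ether COC(Cl)Cl; water O
Why: Rieche formylation can only occur at the two equivalent free positions, each ortho to bromine and activated by an ortho and a para methoxy group.

Step 16
Reactants: 24 6-bromo-2,3,4-trimethoxybenzaldehyde
Product: 25 6-bromo-2,3,4-trihydroxybenzaldehyde
Conditions: BBr3 (4.5 equiv), CH2Cl2, −78 °C to rt; then H2O
Reagents that add atoms: none
Why: Lewis-acid cleavage of the three aryl methyl ethers; the aryl bromide and the aldehyde survive.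

Step 17
Reactants: 25 6-bromo-2,3,4-trihydroxybenzaldehyde
Product: 26 2,3,4-tris(benzyloxy)-6-bromobenzaldehyde
Conditions: BnBr (3.6 equiv), K2CO3, DMF, 60 °C, argon
Reagents that add atoms: benzyl bromide BrCc1ccccc1
Why: Williamson O-benzylation of all three phenols gives the ring C and ring E building block.

Step 18
Reactants: 22 2,6-bis(benzyloxy)-4-[2,4,6-tris(benzyloxy)phenoxy]phenol; 26 2,3,4-tris(benzyloxy)-6-bromobenzaldehyde
Product: 27 2,3,4-tris(benzyloxy)-6-{2,6-bis(benzyloxy)-4-[2,4,6-tris(benzyloxy)phenoxy]phenoxy}benzaldehyde (A–B–C trimer aldehyde)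
Conditions: CuI (20 mol%), picolinic acid (40 mol%), K3PO4, DMSO, 90 °C
Reagents that add atoms: none
Why: Ullmann-type diaryl ether synthesis in which the ortho formyl group activates the bromide and the picolinate ligand tolerates the 2,6-disubstituted phenol.

Step 19
Reactants: 27 A–B–C trimer aldehyde
Product: 29 2,3,4-tris(benzyloxy)-6-{2,6-bis(benzyloxy)-4-[2,4,6-tris(benzyloxy)phenoxy]phenoxy}phenol (A–B–C trimer phenol), via aryl formate 28 (not isolated)
Conditions: mCPBA, CH2Cl2, 0 °C to rt; then K2CO3 (cat.), MeOH–THF, rt, argon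
Reagents that add atoms: 3-chloroperoxybenzoic acid OOC(=O)c1cccc(Cl)c1
Why: Baeyer–Villiger oxidation with migration of the very electron-rich aryl group, then formate methanolysis, turns the formyl carbon position into the ring C hydroxyl.

Step 20
Reactants: 29 A–B–C trimer phenol; 2 2,6-bis(benzyloxy)-4-bromobenzaldehyde
Product: 30 A–B–C–D tetramer aldehyde [2,6-bis(benzyloxy)benzaldehyde carrying at C-4 the aryloxy group derived from phenol 29]
Conditions: CuI (20 mol%), picolinic acid (40 mol%), K3PO4, DMSO, 90 °C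
Reagents that add atoms: none
Why: Ullmann-type etherification of a hindered phenol with an unhindered bromide that is activated by its para formyl group.

Step 21
Reactants: 30 A–B–C–D tetramer aldehyde
Product: 32 A–B–C–D tetramer phenol [2,6-bis(benzyloxy)phenol carrying at C-4 the aryloxy group derived from 29], via aryl formate 31 (not isolated)
Conditions: mCPBA, CH2Cl2, 0 °C to rt; then K2CO3 (cat.), MeOH–THF, rt, argon
Reagents that add atoms: 3-chloroperoxybenzoic acid OOC(=O)c1cccc(Cl)c1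
Why: Baeyer–Villiger oxidation and formate methanolysis unmask the hindered ring D phenol.

Step 22
Reactants: 32 A–B–C–D tetramer phenol; 26 2,3,4-tris(benzyloxy)-6-bromobenzaldehyde
Product: 33 A–B–C–D–E pentamer aldehyde [2,3,4-tris(benzyloxy)benzaldehyde carrying at C-6 the aryloxy group derived from phenol 32]
Conditions: CuI (20 mol%), picolinic acid (40 mol%), K3PO4, DMSO, 90 °C
Reagents that add atoms: none
Why: Ullmann-type diaryl ether synthesis, a repeat of step 18 with the ortho formyl group again activating the bromide.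

Step 23
Reactants: 33 A–B–C–D–E pentamer aldehyde
Product: 35 A–B–C–D–E pentamer phenol [2,3,4-tris(benzyloxy)phenol carrying at C-6 the aryloxy group derived from 32], via aryl formate 34 (not isolated)
Conditions: mCPBA, CH2Cl2, 0 °C to rt; then K2CO3 (cat.), MeOH–THF, rt, argon
Reagents that add atoms: 3-chloroperoxybenzoic acid OOC(=O)c1cccc(Cl)c1
Why: Baeyer–Villiger oxidation and formate methanolysis give the ring E phenol.

Step 24
Reactants: 35 A–B–C–D–E pentamer phenol; 2 2,6-bis(benzyloxy)-4-bromobenzaldehyde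
Product: 36 hexamer aldehyde [2,6-bis(benzyloxy)benzaldehyde carrying at C-4 the aryloxy group derived from phenol 35]
Conditions: CuI (20 mol%), picolinic acid (40 mol%), K3PO4, DMSO, 90 °C
Reagents that add atoms: none
Why: Ullmann-type etherification with the para-formyl-activated bromide attaches ring F.

Step 25
Reactants: 36 hexamer aldehyde
Product: 38 hexamer phenol [2,6-bis(benzyloxy)phenol carrying at C-4 the aryloxy group derived from 35; fifteen benzyl ethers and one free OH], via aryl formate 37 (not isolated)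
Conditions: mCPBA, CH2Cl2, 0 °C to rt; then K2CO3 (cat.), MeOH–THF, rt, argon
Reagents that add atoms: 3-chloroperoxybenzoic acid OOC(=O)c1cccc(Cl)c1
Why: Baeyer–Villiger oxidation and formate methanolysis put the last oxygen on ring F.

Step 26
Reactants: 38 hexamer phenol
Product: 39 target CNP0114537.0 (hexadecahydroxy hexaphenyl pentaether)
Conditions: H2 (1 atm), Pd/C (10%), THF–MeOH, rt; filter and concentrate under argon
Reagents that add atoms: none
Why: Hydrogenolysis cleaves all fifteen benzyl ethers under neutral conditions that leave diaryl ethers and the oxidation-prone polyphenol intact.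

**Compound list**
1 | 4-bromo-2,6-difluorobenzaldehyde | O=Cc1c(F)cc(Br)cc1F | starting material
2 | 2,6-bis(benzyloxy)-4-bromobenzaldehyde | O=Cc1c(OCc7ccccc7)cc(Br)cc1OCc7ccccc7 | intermediate
3 | 2,6-bis(benzyloxy)-4-bromophenyl formate | O=COc1c(OCc7ccccc7)cc(Br)cc1OCc7ccccc7 | intermediate
4 | 2,6-bis(benzyloxy)-4-bromophenol | Oc1c(OCc7ccccc7)cc(Br)cc1OCc7ccccc7 | intermediate
5 | 2-(allyloxy)-1,3-bis(benzyloxy)-5-bromobenzene | C=CCOc1c(OCc7ccccc7)cc(Br)cc1OCc7ccccc7 | intermediate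
6 | [4-(allyloxy)-3,5-bis(benzyloxy)phenyl]lithium | [Li]c1cc(OCc7ccccc7)c(OCC=C)c(OCc7ccccc7)c1 | intermediate
7 | dimethyl [4-(allyloxy)-3,5-bis(benzyloxy)phenyl]boronate | COB(OC)c1cc(OCc7ccccc7)c(OCC=C)c(OCc7ccccc7)c1 | intermediate
8 | 4-(allyloxy)-3,5-bis(benzyloxy)phenol | Oc1cc(OCc7ccccc7)c(OCC=C)c(OCc7ccccc7)c1 | intermediate
9 | dimethyl 2-chloromalonate | COC(=O)C(Cl)C(=O)OC | starting material
10 | dimethyl 2-[4-(allyloxy)-3,5-bis(benzyloxy)phenoxy]malonate | COC(=O)C(Oc1cc(OCc7ccccc7)c(OCC=C)c(OCc7ccccc7)c1)C(=O)OC | intermediate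
11 | 2-[4-(allyloxy)-3,5-bis(benzyloxy)phenoxy]-3-methoxy-3-oxopropanoic acid (racemic) | COC(=O)C(Oc1cc(OCc7ccccc7)c(OCC=C)c(OCc7ccccc7)c1)C(=O)O | intermediate
12 | methyl acetoacetate | CC(=O)CC(=O)OC | starting material
13 | methyl 3-(trimethylsilyloxy)but-2-enoate (E/Z mixture) | COC(=O)C=C(C)O[Si](C)(C)C | intermediate
14 | 1-methoxy-1,3-bis(trimethylsilyloxy)buta-1,3-diene | COC(O[Si](C)(C)C)=CC(=C)O[Si](C)(C)C | intermediate
15 | methyl 2-[4-(allyloxy)-3,5-bis(benzyloxy)phenoxy]-3-chloro-3-oxopropanoate (racemic) | COC(=O)C(Oc1cc(OCc7ccccc7)c(OCC=C)c(OCc7ccccc7)c1)C(=O)Cl | intermediate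
16 | dimethyl 2-[4-(allyloxy)-3,5-bis(benzyloxy)phenoxy]-3-oxo-5-(trimethylsilyloxy)hept-5-enedioate (racemic, E/Z mixture) | COC(=O)C=C(O[Si](C)(C)C)CC(=O)C(Oc1cc(OCc7ccccc7)c(OCC=C)c(OCc7ccccc7)c1)C(=O)OC | intermediate
17 | dimethyl 2-[4-(allyloxy)-3,5-bis(benzyloxy)phenoxy]-3,5-dioxoheptanedioate (racemic) | COC(=O)CC(=O)CC(=O)C(Oc1cc(OCc7ccccc7)c(OCC=C)c(OCc7ccccc7)c1)C(=O)OC | intermediate
18 | methyl 3-[4-(allyloxy)-3,5-bis(benzyloxy)phenoxy]-2,4,6-trihydroxybenzoate | COC(=O)c1c(O)cc(O)c(Oc2cc(OCc7ccccc7)c(OCC=C)c(OCc7ccccc7)c2)c1O | intermediate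
19 | methyl 3-[4-(allyloxy)-3,5-bis(benzyloxy)phenoxy]-2,4,6-tris(benzyloxy)benzoate | COC(=O)c1c(OCc7ccccc7)cc(OCc7ccccc7)c(Oc2cc(OCc7ccccc7)c(OCC=C)c(OCc7ccccc7)c2)c1OCc7ccccc7 | intermediate
20 | 3-[4-(allyloxy)-3,5-bis(benzyloxy)phenoxy]-2,4,6-tris(benzyloxy)benzoic acid | OC(=O)c1c(OCc7ccccc7)cc(OCc7ccccc7)c(Oc2cc(OCc7ccccc7)c(OCC=C)c(OCc7ccccc7)c2)c1OCc7ccccc7 | intermediate
21 | 2-(allyloxy)-1,3-bis(benzyloxy)-5-[2,4,6-tris(benzyloxy)phenoxy]benzene | C=CCOc2c(OCc7ccccc7)cc(Oc1c(OCc7ccccc7)cc(OCc7ccccc7)cc1OCc7ccccc7)cc2OCc7ccccc7 | intermediate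
22 | 2,6-bis(benzyloxy)-4-[2,4,6-tris(benzyloxy)phenoxy]phenol | Oc2c(OCc7ccccc7)cc(Oc1c(OCc7ccccc7)cc(OCc7ccccc7)cc1OCc7ccccc7)cc2OCc7ccccc7 | intermediate
23 | 5-bromo-1,2,3-trimethoxybenzene | COc1cc(Br)cc(OC)c1OC | starting material
24 | 6-bromo-2,3,4-trimethoxybenzaldehyde | O=Cc1c(Br)cc(OC)c(OC)c1OC | intermediate
25 | 6-bromo-2,3,4-trihydroxybenzaldehyde | O=Cc1c(Br)cc(O)c(O)c1O | intermediate
26 | 2,3,4-tris(benzyloxy)-6-bromobenzaldehyde | O=Cc1c(Br)cc(OCc7ccccc7)c(OCc7ccccc7)c1OCc7ccccc7 | intermediate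
27 | A–B–C trimer aldehyde | O=Cc3c(Oc2c(OCc7ccccc7)cc(Oc1c(OCc7ccccc7)cc(OCc7ccccc7)cc1OCc7ccccc7)cc2OCc7ccccc7)cc(OCc7ccccc7)c(OCc7ccccc7)c3OCc7ccccc7 | intermediate
28 | A–B–C trimer formate | O=COc3c(Oc2c(OCc7ccccc7)cc(Oc1c(OCc7ccccc7)cc(OCc7ccccc7)cc1OCc7ccccc7)cc2OCc7ccccc7)cc(OCc7ccccc7)c(OCc7ccccc7)c3OCc7ccccc7 | intermediate
29 | A–B–C trimer phenol | Oc3c(Oc2c(OCc7ccccc7)cc(Oc1c(OCc7ccccc7)cc(OCc7ccccc7)cc1OCc7ccccc7)cc2OCc7ccccc7)cc(OCc7ccccc7)c(OCc7ccccc7)c3OCc7ccccc7 | intermediate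
30 | A–B–C–D tetramer aldehyde | O=Cc4c(OCc7ccccc7)cc(Oc3c(Oc2c(OCc7ccccc7)cc(Oc1c(OCc7ccccc7)cc(OCc7ccccc7)cc1OCc7ccccc7)cc2OCc7ccccc7)cc(OCc7ccccc7)c(OCc7ccccc7)c3OCc7ccccc7)cc4OCc7ccccc7 | intermediate
31 | A–B–C–D tetramer formate | O=COc4c(OCc7ccccc7)cc(Oc3c(Oc2c(OCc7ccccc7)cc(Oc1c(OCc7ccccc7)cc(OCc7ccccc7)cc1OCc7ccccc7)cc2OCc7ccccc7)cc(OCc7ccccc7)c(OCc7ccccc7)c3OCc7ccccc7)cc4OCc7ccccc7 | intermediate
32 | A–B–C–D tetramer phenol | Oc4c(OCc7ccccc7)cc(Oc3c(Oc2c(OCc7ccccc7)cc(Oc1c(OCc7ccccc7)cc(OCc7ccccc7)cc1OCc7ccccc7)cc2OCc7ccccc7)cc(OCc7ccccc7)c(OCc7ccccc7)c3OCc7ccccc7)cc4OCc7ccccc7 | intermediate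
33 | A–B–C–D–E pentamer aldehyde | O=Cc5c(Oc4c(OCc7ccccc7)cc(Oc3c(Oc2c(OCc7ccccc7)cc(Oc1c(OCc7ccccc7)cc(OCc7ccccc7)cc1OCc7ccccc7)cc2OCc7ccccc7)cc(OCc7ccccc7)c(OCc7ccccc7)c3OCc7ccccc7)cc4OCc7ccccc7)cc(OCc7ccccc7)c(OCc7ccccc7)c5OCc7ccccc7 | intermediate
34 | A–B–C–D–E pentamer formate | O=COc5c(Oc4c(OCc7ccccc7)cc(Oc3c(Oc2c(OCc7ccccc7)cc(Oc1c(OCc7ccccc7)cc(OCc7ccccc7)cc1OCc7ccccc7)cc2OCc7ccccc7)cc(OCc7ccccc7)c(OCc7ccccc7)c3OCc7ccccc7)cc4OCc7ccccc7)cc(OCc7ccccc7)c(OCc7ccccc7)c5OCc7ccccc7 | intermediate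
35 | A–B–C–D–E pentamer phenol | Oc5c(Oc4c(OCc7ccccc7)cc(Oc3c(Oc2c(OCc7ccccc7)cc(Oc1c(OCc7ccccc7)cc(OCc7ccccc7)cc1OCc7ccccc7)cc2OCc7ccccc7)cc(OCc7ccccc7)c(OCc7ccccc7)c3OCc7ccccc7)cc4OCc7ccccc7)cc(OCc7ccccc7)c(OCc7ccccc7)c5OCc7ccccc7 | intermediate
36 | hexamer aldehyde | O=Cc6c(OCc7ccccc7)cc(Oc5c(Oc4c(OCc7ccccc7)cc(Oc3c(Oc2c(OCc7ccccc7)cc(Oc1c(OCc7ccccc7)cc(OCc7ccccc7)cc1OCc7ccccc7)cc2OCc7ccccc7)cc(OCc7ccccc7)c(OCc7ccccc7)c3OCc7ccccc7)cc4OCc7ccccc7)cc(OCc7ccccc7)c(OCc7ccccc7)c5OCc7ccccc7)cc6OCc7ccccc7 | intermediate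
37 | hexamer formate | O=COc6c(OCc7ccccc7)cc(Oc5c(Oc4c(OCc7ccccc7)cc(Oc3c(Oc2c(OCc7ccccc7)cc(Oc1c(OCc7ccccc7)cc(OCc7ccccc7)cc1OCc7ccccc7)cc2OCc7ccccc7)cc(OCc7ccccc7)c(OCc7ccccc7)c3OCc7ccccc7)cc4OCc7ccccc7)cc(OCc7ccccc7)c(OCc7ccccc7)c5OCc7ccccc7)cc6OCc7ccccc7 | intermediate
38 | hexamer phenol (pentadecabenzyl ether of the target) | Oc6c(OCc7ccccc7)cc(Oc5c(Oc4c(OCc7ccccc7)cc(Oc3c(Oc2c(OCc7ccccc7)cc(Oc1c(OCc7ccccc7)cc(OCc7ccccc7)cc1OCc7ccccc7)cc2OCc7ccccc7)cc(OCc7ccccc7)c(OCc7ccccc7)c3OCc7ccccc7)cc4OCc7ccccc7)cc(OCc7ccccc7)c(OCc7ccccc7)c5OCc7ccccc7)cc6OCc7ccccc7 | intermediate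
39 | CNP0114537.0 (achiral) | Oc1cc(O)c(Oc2cc(O)c(Oc3cc(O)c(O)c(O)c3Oc3cc(O)c(Oc4cc(O)c(O)c(O)c4Oc4cc(O)c(O)c(O)c4)c(O)c3)c(O)c2)c(O)c1 | target

**Step count and risks**
Total steps: 26. Longest linear sequence: 21 steps (steps 1–6, 9–14 and 18–26).

The three steps most likely to fail:

Step 9. The aryloxymalonyl chloride may decompose or react at the wrong carbon of the dienolate. The fallback replaces the silyl dienolate by a doubly activated magnesium enolate, which also gives the later ring closure a more acidic nucleophile. It sets out from acid 11. The acid chloride 15 is made as before and added to dimethyl 3-oxopentanedioate, MgCl2 and pyridine in CH2Cl2 at 0 °C, giving trimethyl 1-[4-(allyloxy)-3,5-bis(benzyloxy)phenoxy]-2,4-dioxopentane-1,3,5-tricarboxylate F1. Mg(OMe)2 in refluxing MeOH closes it to dimethyl 5-[4-(allyloxy)-3,5-bis(benzyloxy)phenoxy]-2,4,6-trihydroxybenzene-1,3-dicarboxylate F2. BnBr and K2CO3 in DMF give dimethyl 5-[4-(allyloxy)-3,5-bis(benzyloxy)phenoxy]-2,4,6-tris(benzyloxy)benzene-1,3-dicarboxylate F3, and KOH in aqueous dioxane gives 5-[4-(allyloxy)-3,5-bis(benzyloxy)phenoxy]-2,4,6-tris(benzyloxy)benzene-1,3-dicarboxylic acid F4. Twofold silver-catalysed protodecarboxylation (Ag2CO3, AcOH, DMSO, 120 °C) comes back to the route at compound 21.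

Step 10. The ring closure may stop at 4-hydroxy-2-pyranones (O-acylation) or suffer retro-Claisen methanolysis. The fallback makes the hindered A–O–B ether by cross-coupling and gives up the ring synthesis. It sets out from bromide 5. Commercial 2,4,6-trihydroxybenzaldehyde is benzylated (BnBr, K2CO3, DMF) to 2,4,6-tris(benzyloxy)benzaldehyde F5, oxidised with mCPBA to 2,4,6-tris(benzyloxy)phenyl formate F6, and methanolysed (K2CO3, MeOH) to 2,4,6-tris(benzyloxy)phenol F7. Coupling of this phenol with 5 (CuI, picolinic acid, K3PO4, DMSO, 90 °C) comes back to the route at compound 21.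

Step 22 (step 18 is the same reaction on a smaller phenol). The ether formed has three ortho substituents and the phenol is large. The fallback changes the aryl partner from an electrophile to a boron nucleophile and couples oxidatively. It sets out from bromide 26. Miyaura borylation (B2pin2, Pd(dppf)Cl2, KOAc, dioxane, 90 °C) gives 2,3,4-tris(benzyloxy)-6-(4,4,5,5-tetramethyl-1,3,2-dioxaborolan-2-yl)benzaldehyde F8. Chan–Lam coupling of this boronate with phenol 32 (Cu(OAc)2, B(OH)3, 4 Å molecular sieves, MeCN, air, 70 °C) comes back to the route at compound 33. With phenol 22 the same sequence comes back at compound 27.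

**Further compounds**
F1 | step 9 | trimethyl 1-[4-(allyloxy)-3,5-bis(benzyloxy)phenoxy]-2,4-dioxopentane-1,3,5-tricarboxylate | COC(=O)CC(=O)C(C(=O)OC)C(=O)C(Oc1cc(OCc7ccccc7)c(OCC=C)c(OCc7ccccc7)c1)C(=O)OC
F2 | step 9 | dimethyl 5-[4-(allyloxy)-3,5-bis(benzyloxy)phenoxy]-2,4,6-trihydroxybenzene-1,3-dicarboxylate | COC(=O)c1c(O)c(C(=O)OC)c(O)c(Oc2cc(OCc7ccccc7)c(OCC=C)c(OCc7ccccc7)c2)c1O
F3 | step 9 | dimethyl 5-[4-(allyloxy)-3,5-bis(benzyloxy)phenoxy]-2,4,6-tris(benzyloxy)benzene-1,3-dicarboxylate | COC(=O)c1c(OCc7ccccc7)c(C(=O)OC)c(OCc7ccccc7)c(Oc2cc(OCc7ccccc7)c(OCC=C)c(OCc7ccccc7)c2)c1OCc7ccccc7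
F4 | step 9 | 5-[4-(allyloxy)-3,5-bis(benzyloxy)phenoxy]-2,4,6-tris(benzyloxy)benzene-1,3-dicarboxylic acid | OC(=O)c1c(OCc7ccccc7)c(C(=O)O)c(OCc7ccccc7)c(Oc2cc(OCc7ccccc7)c(OCC=C)c(OCc7ccccc7)c2)c1OCc7ccccc7
F5 | step 10 | 2,4,6-tris(benzyloxy)benzaldehyde | O=Cc1c(OCc7ccccc7)cc(OCc7ccccc7)cc1OCc7ccccc7
F6 | step 10 | 2,4,6-tris(benzyloxy)phenyl formate | O=COc1c(OCc7ccccc7)cc(OCc7ccccc7)cc1OCc7ccccc7
F7 | step 10 | 2,4,6-tris(benzyloxy)phenol | Oc1c(OCc7ccccc7)cc(OCc7ccccc7)cc1OCc7ccccc7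
F8 | step 22 | 2,3,4-tris(benzyloxy)-6-(4,4,5,5-tetramethyl-1,3,2-dioxaborolan-2-yl)benzaldehyde | O=Cc1c(B2OC(C)(C)C(C)(C)O2)cc(OCc7ccccc7)c(OCc7ccccc7)c1OCc7ccccc7
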